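**Retrosynthetic overview**
1. Target ⇐ its 7,2′,4′-tri-O-allyl ether, freed last by neutral palladium-mediated deallylation (no acid near the prenyl groups or the tertiary ketol).
2. C3 carbinol ⇐ protected isoflavone: one-flask conjugate hydride addition and reagent-controlled enolate hydroxylation (the chemical counterpart of isoflavone reduction plus 3-hydroxylation) sets the only stereocentre.
3. Isoflavone ⇐ 2′-hydroxychalcone in one flask: phenol oxa-Michael closure of ring C (chalcone isomerase step), then oxidative C2→C3 aryl shift with trivalent iodine (isoflavone synthase step), both prenyl groups already in place.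
4. Chalcone ⇐ Claisen–Schmidt union of 3,5-di-C-prenylated resacetophenone (direct phenoxide C-prenylation, prenyltransferase-like) with 2,4-bis(allyloxy)benzaldehyde.
5. Ring order: rings A and B are bought as benzene rings; ring C is the only ring formed (step 5).

Assumption: the given SMILES is the (3R) enantiomer, and oxaziridine 11 is taken to attack the C3 Re face as in the 2-substituted 1-tetralone and 3-benzylchroman-4-one series; if the first run shows the opposite sense, the mirror-image reagent (also sold) is used with nothing else changed.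

**Route**

Step 1
Reactants: 1 2,4-dihydroxyacetophenone; 2 prenyl bromide (1-bromo-3-methylbut-2-ene)
Product: 3 1-[2,4-dihydroxy-3,5-bis(3-methylbut-2-en-1-yl)phenyl]ethan-1-one
Conditions: 2 (2.5 equiv), KOH (10% aq), 0 °C to rt, 16 h; chromatography, mono-prenyl ketones resubmitted
Reagents that add atoms: prenyl bromide 2, CC(C)=CCBr
Why: In water the resorcinol-type dianion of 1 is alkylated at carbon rather than oxygen, first at C3 between the two oxygens and then at C5 (phenoxide C-allylation, the chemical counterpart of an aromatic prenyltransferase); the yield is modest (roughly 15–25%) but the material is very cheap.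

Step 2
Reactants: 3 1-[2,4-dihydroxy-3,5-bis(3-methylbut-2-en-1-yl)phenyl]ethan-1-one; 4 allyl bromide (3-bromoprop-1-ene)
Product: 5 1-[4-(allyloxy)-2-hydroxy-3,5-bis(3-methylbut-2-en-1-yl)phenyl]ethan-1-one
Conditions: 4 (1.2 equiv), K2CO3, acetone, 56 °C
Reagents that add atoms: allyl bromide 4, C=CCBr
Why: The 2-OH is locked in a hydrogen bond to the acetyl oxygen and is far less acidic and nucleophilic, so the Williamson etherification takes place only at the 4-OH.

Step 3
Reactants: 6 2,4-dihydroxybenzaldehyde; 4 allyl bromide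
Product: 7 2,4-bis(allyloxy)benzaldehyde
Conditions: 4 (2.5 equiv), K2CO3, DMF, 60 °C
Reagents that add atoms: allyl bromide 4, C=CCBr
Why: Double Williamson etherification; DMF and gentle heat are enough to alkylate the chelated 2-OH as well.

Step 4
Reactants: 5 1-[4-(allyloxy)-2-hydroxy-3,5-bis(3-methylbut-2-en-1-yl)phenyl]ethan-1-one; 7 2,4-bis(allyloxy)benzaldehyde
Product: 8 (E)-3-[2,4-bis(allyloxy)phenyl]-1-[4-(allyloxy)-2-hydroxy-3,5-bis(3-methylbut-2-en-1-yl)phenyl]prop-2-en-1-one
Conditions: KOH (50% aq), EtOH, rt, 24–48 h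
Reagents that add atoms: none
Why: Claisen–Schmidt (crossed aldol) condensation in which only the methyl ketone can enolise and the aldehyde has no α-hydrogen, with E1cB dehydration giving the E-enone; aryl allyl ethers and prenyl groups are inert to hydroxide.

Step 5
Reactants: 8 (E)-3-[2,4-bis(allyloxy)phenyl]-1-[4-(allyloxy)-2-hydroxy-3,5-bis(3-methylbut-2-en-1-yl)phenyl]prop-2-en-1-one
Product: 10 7-(allyloxy)-3-[2,4-bis(allyloxy)phenyl]-6,8-bis(3-methylbut-2-en-1-yl)-4H-chromen-4-one, via flavanone 9 (not isolated)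
Conditions: NaOAc (2.0 equiv), MeOH, 65 °C, 24 h; then 0 °C, HC(OMe)3, H2SO4 (2.3 equiv), PhI(OAc)2 (1.2 equiv), 0 °C to rt, 1–2 h
Reagents that add atoms: none
Why: Proposed new method: acetate-mediated 6-endo oxa-Michael closure of the chelated phenol onto the enone gives flavanone 9, whose enolised ketone is attacked at C3 by the trivalent iodine electrophile in the acidic orthoformate medium, and loss of iodobenzene with anti migration of the electron-rich 2,4-dialkoxyphenyl group from C2 to C3, then loss of the C3 proton, gives the isoflavone (hypervalent-iodine 2,3-aryl shift of flavanones is the closest known reaction); the untested part is carrying two prenyl groups and three allyl ethers through it, which rests on enol attack being much faster than attack on an isolated alkene, as when prenylated phenols are oxidised with PhI(OAc)2 and keep their prenyl alkenes.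

Step 6
Reactants: 10 7-(allyloxy)-3-[2,4-bis(allyloxy)phenyl]-6,8-bis(3-methylbut-2-en-1-yl)-4H-chromen-4-one; 11 (+)-[(8,8-dichlorocamphoryl)sulfonyl]oxaziridine (enantiomer made from (1S)-(+)-10-camphorsulfonic acid)
Product: 13 (3R)-7-(allyloxy)-3-[2,4-bis(allyloxy)phenyl]-3-hydroxy-6,8-bis(3-methylbut-2-en-1-yl)-2,3-dihydro-4H-chromen-4-one, via potassium enolate 12 (not isolated)
Conditions: KBH(s-Bu)3 (1.05 equiv), THF, −78 °C, 1 h; then 11 (1.5 equiv), −78 to −40 °C; AcOH, −78 °C
Reagents that add atoms: oxaziridine 11, O=S1(=O)C[C@]23CC[C@H](C(Cl)(Cl)[C@]24ON14)C3(C)C (transfers its oxygen atom)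
Why: Proposed new method: 1,4-hydride delivery from the bulky borohydride to C2 of the vinylogous ester (known for isoflavones) gives the tetrasubstituted potassium enolate 12 regiospecifically, and the camphor-derived N-sulfonyloxaziridine then transfers oxygen to the Re face of C3 by SN2-type attack on its N–O bond (Davis asymmetric enolate hydroxylation, closest precedent the sodium enolates of 2-substituted 1-tetralones and 3-benzylchroman-4-ones), so the reagent alone sets the (3R) carbinol; telescoping the reduction with the chiral hydroxylation is the untested part.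

Step 7
Reactants: 13 (3R)-7-(allyloxy)-3-[2,4-bis(allyloxy)phenyl]-3-hydroxy-6,8-bis(3-methylbut-2-en-1-yl)-2,3-dihydro-4H-chromen-4-one
Product: 14 (3R)-3-(2,4-dihydroxyphenyl)-3,7-dihydroxy-6,8-bis(3-methylbut-2-en-1-yl)-2,3-dihydro-4H-chromen-4-one
Conditions: Pd(PPh3)4 (5 mol%), morpholine (10 equiv), degassed THF, rt
Reagents that add atoms: none
Why: Tsuji–Trost deallylation, in which zerovalent palladium ionises each aryl allyl ether to a phenoxide and an η3-allyl palladium cation that morpholine captures; C-prenyl groups carry no leaving group, no acid is present to cyclise them onto the phenols, and the quaternary C3 cannot epimerise.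

**Compound list**
1 | 1-(2,4-dihydroxyphenyl)ethan-1-one (2,4-dihydroxyacetophenone) | CC(=O)c1ccc(O)cc1O | starting material
2 | 1-bromo-3-methylbut-2-ene (prenyl bromide) | CC(C)=CCBr | starting material
3 | 1-[2,4-dihydroxy-3,5-bis(3-methylbut-2-en-1-yl)phenyl]ethan-1-one | CC(=O)c1cc(CC=C(C)C)c(O)c(CC=C(C)C)c1O | intermediate
4 | 3-bromoprop-1-ene (allyl bromide) | C=CCBr | starting material
5 | 1-[4-(allyloxy)-2-hydroxy-3,5-bis(3-methylbut-2-en-1-yl)phenyl]ethan-1-one | CC(=O)c1cc(CC=C(C)C)c(OCC=C)c(CC=C(C)C)c1O | intermediate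
6 | 2,4-dihydroxybenzaldehyde | O=Cc1ccc(O)cc1O | starting material
7 | 2,4-bis(allyloxy)benzaldehyde | O=Cc1ccc(OCC=C)cc1OCC=C | intermediate
8 | (E)-3-[2,4-bis(allyloxy)phenyl]-1-[4-(allyloxy)-2-hydroxy-3,5-bis(3-methylbut-2-en-1-yl)phenyl]prop-2-en-1-one (chalcone) | O=C(/C=C/c1ccc(OCC=C)cc1OCC=C)c1cc(CC=C(C)C)c(OCC=C)c(CC=C(C)C)c1O | intermediate
9 | racemic 7-(allyloxy)-2-[2,4-bis(allyloxy)phenyl]-6,8-bis(3-methylbut-2-en-1-yl)-2,3-dihydro-4H-chromen-4-one (flavanone) | O=C1CC(c2ccc(OCC=C)cc2OCC=C)Oc2c1cc(CC=C(C)C)c(OCC=C)c2CC=C(C)C | intermediate (not isolated)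
10 | 7-(allyloxy)-3-[2,4-bis(allyloxy)phenyl]-6,8-bis(3-methylbut-2-en-1-yl)-4H-chromen-4-one (isoflavone) | O=c1c(-c2ccc(OCC=C)cc2OCC=C)coc2c1cc(CC=C(C)C)c(OCC=C)c2CC=C(C)C | intermediate
11 | (+)-[(8,8-dichlorocamphoryl)sulfonyl]oxaziridine from (1S)-(+)-10-camphorsulfonic acid; (4aS,7S,8aR)-8,8-dichloro-9,9-dimethyltetrahydro-4H-4a,7-methanooxazirino[3,2-i][2,1]benzisothiazole 3,3-dioxide | O=S1(=O)C[C@]23CC[C@H](C(Cl)(Cl)[C@]24ON14)C3(C)C | starting material
12 | potassium 7-(allyloxy)-3-[2,4-bis(allyloxy)phenyl]-6,8-bis(3-methylbut-2-en-1-yl)-2H-chromen-4-olate | [K+].[O-]C1=C(c2ccc(OCC=C)cc2OCC=C)COc2c1cc(CC=C(C)C)c(OCC=C)c2CC=C(C)C | intermediate (not isolated)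
13 | (3R)-7-(allyloxy)-3-[2,4-bis(allyloxy)phenyl]-3-hydroxy-6,8-bis(3-methylbut-2-en-1-yl)-2,3-dihydro-4H-chromen-4-one | CC(C)=CCc1cc2c(c(CC=C(C)C)c1OCC=C)OC[C@](O)(c1ccc(OCC=C)cc1OCC=C)C2=O | intermediate
14 | (3R)-3-(2,4-dihydroxyphenyl)-3,7-dihydroxy-6,8-bis(3-methylbut-2-en-1-yl)-2,3-dihydro-4H-chromen-4-one | CC(C)=CCc1cc2c(c(CC=C(C)C)c1O)OC[C@](O)(c1ccc(O)cc1O)C2=O | target

**Step count and risks**
Total steps: 7. Longest linear sequence: 6 (steps 1, 2, 4, 5, 6, 7; step 3 is a one-step side branch).

Steps most likely to fail: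

Step 5. The acid may add methanol across a prenyl alkene, the iodine reagent may attack an alkene, ring contraction to a dihydrobenzofuran ester may compete with the aryl shift, and any 8 that has not cyclised is lost. The fallback sets out from 8 and comes back at 10 without any electrophilic oxidant. The chelated phenol of 8 is capped with MOMCl and i-Pr2NEt to give the 2′-O-methoxymethyl chalcone F1. Weitz–Scheffer epoxidation (H2O2, NaOH, MeOH/THF, 0 °C), which does not touch prenyl or allyl alkenes, gives the racemic trans-epoxy ketone F2. BF3·OEt2 (CH2Cl2, −78 °C) opens the epoxide at the benzylic carbon and the aroyl group shifts (Meinwald-type rearrangement) to give the 2-aryl-3-aryl-3-oxopropanal F3, which has the same connectivity as the aryl-shift product. Brief HCl in MeOH at rt removes the methoxymethyl group; the phenol closes on the aldehyde and the resulting 2-hydroxyisoflavanone loses water to give 10.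

Step 6. The borane-containing potassium enolate may give lower ee than the sodium enolates of the precedent, and the facial sense must be confirmed. The fallback sets out from 10 and comes back at 13, with control moved from a chiral oxidant to a chiral ion pair. Compound 10 is reduced with KBH(s-Bu)3 as before but quenched with AcOH, and the racemic isoflavanone F4 is isolated. F4 is then hydroxylated with O2 (1 atm) and P(OEt)3 in toluene over 50% aq KOH at −20 °C under a chiral ammonium phase-transfer catalyst, N-(9-anthracenylmethyl)cinchonidinium or -cinchoninium chloride, using the pseudoenantiomer that gives the (3R) alcohol.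

Step 1. Low yield and separation from the 3-prenyl, 5-prenyl and O-prenyl isomers. The fallback sets out from 1 and comes back at 3, replacing phenoxide C-alkylation by cross-coupling. Compound 1 is iodinated at both activated positions (I2, HIO3, aq EtOH) to give 1-(2,4-dihydroxy-3,5-diiodophenyl)ethan-1-one F5. Both iodides are then exchanged for prenyl by Stille coupling with tributyl(3-methylbut-2-en-1-yl)stannane (Pd(PPh3)4, LiCl, DMF, 90 °C).

**Further compounds**
F1 | step 5 | (E)-3-[2,4-bis(allyloxy)phenyl]-1-[4-(allyloxy)-2-(methoxymethoxy)-3,5-bis(3-methylbut-2-en-1-yl)phenyl]prop-2-en-1-one | O=C(/C=C/c1ccc(OCC=C)cc1OCC=C)c1cc(CC=C(C)C)c(OCC=C)c(CC=C(C)C)c1OCOC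
F2 | step 5 | racemic trans-[4-(allyloxy)-2-(methoxymethoxy)-3,5-bis(3-methylbut-2-en-1-yl)phenyl]{3-[2,4-bis(allyloxy)phenyl]oxiran-2-yl}methanone (one enantiomer drawn) | O=C([C@H]1O[C@@H]1c1ccc(OCC=C)cc1OCC=C)c1cc(CC=C(C)C)c(OCC=C)c(CC=C(C)C)c1OCOC
F3 | step 5 | racemic 2-[2,4-bis(allyloxy)phenyl]-3-[4-(allyloxy)-2-(methoxymethoxy)-3,5-bis(3-methylbut-2-en-1-yl)phenyl]-3-oxopropanal | O=CC(c1ccc(OCC=C)cc1OCC=C)C(=O)c1cc(CC=C(C)C)c(OCC=C)c(CC=C(C)C)c1OCOC
F4 | step 6 | racemic 7-(allyloxy)-3-[2,4-bis(allyloxy)phenyl]-6,8-bis(3-methylbut-2-en-1-yl)-2,3-dihydro-4H-chromen-4-one | O=C1C(c2ccc(OCC=C)cc2OCC=C)COc2c1cc(CC=C(C)C)c(OCC=C)c2CC=C(C)C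
F5 | step 1 | 1-(2,4-dihydroxy-3,5-diiodophenyl)ethan-1-one | CC(=O)c1cc(I)c(O)c(I)c1O
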